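The readings are calculated for an exercise; the scatter is artificial.

Set a straight line through the last grey reading against a curve that falls with the substrate left, and at 15 h the two stand 11 percentage points apart. That is more than the 3 points that one standard deviation in that reading moves the outcome, and more than the 2.3 points that starting the clock at the first reading moves it.

common to all: substrate 0.80 M; gas phase 54 mM (held); catalyst 1.6 mM; added ligand 3.7 mM

| flask | remark | time |
|---|---|---|
| grey | the very flask that is asked about, followed so far |  |
| flask |  | 15 h |

- grey (time / h: product / %): 0.250: 0.1; 0.417: 2.7; 0.833: 3.5; 1.50: 5.7; 3.00: 11.2

(each reading ± 1 percentage point)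

- the analysis behind the earlier runs scatters by 1 percentage point, standard deviation
- at the start none of the gas phase is in solution

- product at 15 h, in percent of the substrate charged
- concentration of dissolved gas in solution at 15 h, in percent of saturation

The charges need no care, since the grey run is this very flask and they cancel. So get the form of the curve right first: carry the mean constant, the logarithm of one over the fraction of substrate left, divided by the time, a mean pseudo-first-order constant. From the last grey reading it is 0.0396 /h, and held to 15 h it gives me 44.8% of product.

The forecast gives 45% (31% to 56%) and 88% of saturation (50% to 99%), and says of the readings that “they cannot separate these cases”.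

The flask gives 38.6% and 89.9% of saturation.

    substrate + dissolved gas + catalyst → catalyst + product (k = 0.555 /M²/s)
    dissolved gas + catalyst ⇌ idle complex A, settled at all times (K = 41.0 /M)
    gas phase ⇌ dissolved gas, rate k3*(csat - [dissolved gas]) (kL = 7.21 × 10⁻⁴ /s)
    catalyst + added ligand ⇌ idle complex B (K = 875 /M, k = 0.0230 /M/s)

Put that product back through the mean constant and the flask has 0.0325 /h, lower than the 0.0396 /h of the grey run. The same flask read at 2.5 d, with 83.1% of product, has 0.0296 /h, with catalyst at 17.4% against 18.4% at 15.0 h. The pairing of dissolved gas with catalyst to idle complex A, both ways, is one part of what holds the product of this flask down, and it acts together with the hour of the reading: without the pairing, product at 15 h stands at 54.7% instead of 38.6%, and read at 150 h the same flask holds 98.8%.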